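If E were to lead at the end of the flask, D would have to sink below E by 50 min. I asked what that would take.

| setting | elm | ash | flask |
|---|---|---|---|
| G | 0.98 M | 0.49 M | 0.98 M |
| remark | the very flask that is asked about, followed so far | run made earlier |  |
| time |  |  | 50 min |

| run | time / min | D / % | E / % |
|---|---|---|---|
| elm | 1.50 | 33.4 | 22.4 |
| elm | 4.00 | 43.8 | 25.6 |
| elm | 8.00 | 46.7 | 21.7 |
| elm | 20.0 | 42.9 | 11.3 |
| ash | 12.0 | 28.5 | 25.3 |
| ash | 25.0 | 5.3 | 20.4 |
| ash | 40.0 | 0.8 | 12.4 |
| ash | 50.0 | 0 | 8.0 |

(scatter of a reading: 1 percentage point)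

* ratio of D to E at 6.0 s
* ratio of D to E at 2.0 min
* ratio of D to E at 50 min
* which of D and E there is more of at 50 min

- a reading or a percentage of D counts all its forms, free or not

1. The charges differ, so I compared molar amounts. In the ash run, E stood at 0.100 M at 25.0 min, with D down to 5.3%. In the elm run, it stood at 0.111 M at 20.0 min.

2. From these two readings I took the first value as the hold level of E: the molar amount at which I expected E to wait while a stock of D lasted. In the flask, that is 10.2% of the G charged.

3. The elm run held 0.420 M of D at 20.0 min. To reach the hold level by 50 min, D had to lose 0.0107 M min⁻¹.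

4. Between its first two readings, the ash run lost D at 0.00874 M min⁻¹, which is slower than that need. I assumed this steady, zero-order loss for the flask. So I expected D to stay ahead at 16.1%, a ratio of 1.58.

5. The forecast gave 1.5 (1.2 to 1.9) at 6.0 s, 1.53 (1.42 to 1.68) at 2.0 min, and 8 (3 to 13) at 50 min, with D ahead. It had E “leaving about 3% at 50 min”. Its late ratio stood above mine, though we agreed on the lead.

6. The flask gave ratios of 1.85, 1.48 and 1.71, with D ahead at 17.4% against 10.1% for E.

    J ⇌ D (K = 0.420, k = 0.0150 s⁻¹)
    J → Q (k = 0.00350 s⁻¹)
    G → J (k = 0.0440 s⁻¹)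
    G ⇌ X (K = 14.0, k = 7.70 × 10⁻⁴ s⁻¹)
    L ⇌ D, rate k5*(cs5 - [D]) while solid is left; crystals form when [D] > cs5 (solubility = 24.0 mM, k = 0.0830 s⁻¹)
    J ⇌ E (K = 2.30, k = 0.00760 s⁻¹)

The reverse step from E to J was part of what kept D ahead: in the same flask without that step, the ratio at 50 min fell to 4.51 × 10⁻⁵ and E led. The hold level had given E as 10.2%, and the flask held 10.1%. For the flask charged with 2.5 M of G, the hold level gives 4.00%, and that flask held 4.03% of E.

(The data were generated by integration for an exercise; the scatter is artificial.)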